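**Strategy.** The route rests on a (4+3) disconnection of the dihydrooxepine ring fused to ring A (benzoxepine numbering). The C5–C5a–C9a edge of ring A is carried as a 1,3-bis-electrophile: a chloromethyl group on C5a and a chloride on C9a, para to a formyl group at C7. The O1–C2–C3(Me)=C4 unit is a Z-locked 1,4-bis-nucleophile, the cyclic alkenylboronic hemiester 4-methyl-1,2-oxaborol-2(5H)-ol. One palladium-catalysed operation joins C4 to C5 (Suzuki–Miyaura coupling) and O1 to C9a (aryl etherification). It exploits that the ring oxygen sits para to the acyl-bearing carbon C7 and on the carbon next to the one bearing the benzylic CH2. The dihydrochalcone chain is then grown from the C7 aldehyde.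

Key step: step 5

Remark: compounds 1, 2, 9 and 14 are taken as commercial. The target has no stereocentre; the only one on the route (the carbinol of 18) is formed racemic and removed in step 9.

Step 1
Reactants: 1 4-chloro-2,6-difluorobenzaldehyde; 2 2-(trimethylsilyl)ethanol (2.2 equiv)
Product: 3 4-chloro-2,6-bis[2-(trimethylsilyl)ethoxy]benzaldehyde
Conditions: NaH (2.3 equiv), THF, 0 → 50 °C
Reagents that add atoms: none
Why: Double SNAr, in which the two fluorides ortho to the formyl group are far better leaving groups than the para chloride, so the alkoxide of 2 should replace both and leave the C–Cl bond for the key step.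

Step 2
Reactants: 3 4-chloro-2,6-bis[2-(trimethylsilyl)ethoxy]benzaldehyde
Product: 6 4-chloro-3-(hydroxymethyl)-2,6-bis[2-(trimethylsilyl)ethoxy]benzaldehyde, via lithium α-amino alkoxide 4 (not isolated), via ring-lithiated α-amino alkoxide 5 (not isolated)
Conditions: LiN(Me)CH2CH2NMe2 (from N,N,N′-trimethylethylenediamine and n-BuLi), THF, −20 °C; s-BuLi, −78 °C; CH2O (gas), −78 °C → rt; H2O
Reagents that add atoms: formaldehyde, C=O
Why: In situ protection of the aldehyde as its α-amino alkoxide, then directed ortho-metalation at the only ring C–H type (flanked by chlorine and an alkoxy group, the two sites being equivalent by symmetry) and trapping with monomeric formaldehyde should give the hydroxymethyl group, the transient aminal stereocentre being lost on work-up.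

Step 3
Reactants: 6 4-chloro-3-(hydroxymethyl)-2,6-bis[2-(trimethylsilyl)ethoxy]benzaldehyde
Product: 8 4-chloro-3-(chloromethyl)-2,6-bis[2-(trimethylsilyl)ethoxy]benzaldehyde, via benzylic mesylate 7 (not isolated)
Conditions: MsCl, Et3N, CH2Cl2, 0 °C → rt
Reagents that add atoms: methanesulfonyl chloride, CS(=O)(=O)Cl
Why: Mesylation of the electron-rich benzylic alcohol followed by in situ nucleophilic displacement of the mesylate by chloride should give the benzylic chloride under non-acidic conditions that spare the silylethyl ethers and the aldehyde.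

Step 4
Reactants: 9 prop-2-yn-1-ol
Product: 11 4-methyl-1,2-oxaborol-2(5H)-ol, via chelated alkenylmagnesium alkoxide 10 (not isolated)
Conditions: MeMgBr (2.5 equiv), CuI (10 mol %), THF, 0 °C → reflux; B(OMe)3, −20 °C → rt; 1 M HCl
Reagents that add atoms: methylmagnesium bromide, C[Mg]Br; trimethyl borate, COB(OC)OC; water, O
Why: Copper-catalysed anti carbomagnesiation of the propargylic alkoxide places methyl on the internal carbon and magnesium on the terminal carbon cis to the CH2O group, and borylation of this alkenyl Grignard reagent followed by acidic work-up should give the cyclic alkenylboronic hemiester, whose five-membered ring fixes the Z geometry.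

Step 5
Reactants: 8 4-chloro-3-(chloromethyl)-2,6-bis[2-(trimethylsilyl)ethoxy]benzaldehyde; 11 4-methyl-1,2-oxaborol-2(5H)-ol
Product: 13 3-methyl-6,8-bis[2-(trimethylsilyl)ethoxy]-2,5-dihydro-1-benzoxepine-7-carbaldehyde, via Z-allylic alcohol 12 (not isolated)
Conditions: Pd(OAc)2 (5 mol %), 2-(di-tert-butylphosphino)-1,1′-binaphthyl (10 mol %), Cs2CO3 (3 equiv), H2O (2 equiv), toluene, 45 °C then 85 °C, one pot
Reagents that add atoms: none
Why: Zerovalent palladium should insert first into the benzylic C–Cl bond of 8 (SN2-type oxidative addition, faster than insertion into the ortho-substituted aryl C–Cl bond), the cesium boronate of 11 transfers its alkenyl carbon C4 with retention, and reductive elimination forms the C4–C5 bond to give the Z-allylic alcohol 12, whose oxygen is freed from boron by carbonate and water. At the higher temperature the same catalyst inserts into the aryl C–Cl bond at C9a, which the para formyl group at C7 activates, and alkoxide exchange followed by C–O reductive elimination forms the O1–C9a bond. The closest known reaction types are the Suzuki–Miyaura coupling of benzylic chlorides with alkenylboron reagents and the intramolecular Buchwald–Hartwig-type etherification of aryl chlorides with primary alcohols, run here as one domino (4+3) annulation. The seven-membered ring is closed by reductive elimination from an eight-membered aryl-palladium alkoxide chelate, that is by ipso attack of O1 on C9a; no stereocentre is formed, and the Z geometry that the ring requires is delivered by the oxaborole. The step needs site selectivity between the two C–Cl bonds and suppression of β-hydride elimination from the palladium alkoxide: the first is secured by the intrinsic reactivity gap and the staged temperature, the second by the bulky di-tert-butyl biaryl phosphine. A direct SNAr displacement of the formyl-activated chloride by the tethered alkoxide would lead to the same product.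

Step 6
Reactants: 14 4-(2-bromoethyl)-1,2-dimethoxybenzene
Product: 15 4-(2-bromoethyl)benzene-1,2-diol
Conditions: BBr3 (2.5 equiv), CH2Cl2, −78 °C → rt; H2O
Reagents that add atoms: none
Why: Lewis acid cleavage of both aryl methyl ethers (BBr3 demethylation) should give the catechol while the primary alkyl bromide stays untouched.

Step 7
Reactants: 15 4-(2-bromoethyl)benzene-1,2-diol
Product: 16 4-(2-bromoethyl)-1,2-bis(tert-butyldimethylsilyloxy)benzene
Conditions: TBSCl (2.4 equiv), imidazole, CH2Cl2, 0 °C → rt
Reagents that add atoms: tert-butyldimethylsilyl chloride, CC(C)(C)[Si](C)(C)Cl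
Why: Silyl ether formation at both phenols should give a fluoride-labile protected catechol that tolerates Grignard formation.

Step 8
Reactants: 13 3-methyl-6,8-bis[2-(trimethylsilyl)ethoxy]-2,5-dihydro-1-benzoxepine-7-carbaldehyde; 16 4-(2-bromoethyl)-1,2-bis(tert-butyldimethylsilyloxy)benzene
Product: 18 3-[3,4-bis(tert-butyldimethylsilyloxy)phenyl]-1-{3-methyl-6,8-bis[2-(trimethylsilyl)ethoxy]-2,5-dihydro-1-benzoxepin-7-yl}propan-1-ol, via Grignard reagent 17 (not isolated)
Conditions: Mg, I2 (cat.), THF, 35 °C; then 13, THF, −20 → 0 °C; aq NH4Cl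
Reagents that add atoms: none
Why: Grignard addition to the aldehyde should give the secondary alcohol, whose new carbinol stereocentre is formed as a racemate without control because step 9 removes it.

Step 9
Reactants: 18 3-[3,4-bis(tert-butyldimethylsilyloxy)phenyl]-1-{3-methyl-6,8-bis[2-(trimethylsilyl)ethoxy]-2,5-dihydro-1-benzoxepin-7-yl}propan-1-ol
Product: 19 3-[3,4-bis(tert-butyldimethylsilyloxy)phenyl]-1-{3-methyl-6,8-bis[2-(trimethylsilyl)ethoxy]-2,5-dihydro-1-benzoxepin-7-yl}propan-1-one
Conditions: Dess–Martin periodinane, CH2Cl2, 0 °C → rt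
Reagents that add atoms: none
Why: Dess–Martin oxidation of the benzylic secondary alcohol should give the aryl ketone under near-neutral conditions that leave the silyl ethers, the trisubstituted alkene and the allyl aryl ether untouched.

Step 10
Reactants: 19 3-[3,4-bis(tert-butyldimethylsilyloxy)phenyl]-1-{3-methyl-6,8-bis[2-(trimethylsilyl)ethoxy]-2,5-dihydro-1-benzoxepin-7-yl}propan-1-one
Product: 20 3-(3,4-dihydroxyphenyl)-1-(6,8-dihydroxy-3-methyl-2,5-dihydro-1-benzoxepin-7-yl)propan-1-one
Conditions: TBAF (8 equiv), THF/DMF, 0 → 50 °C, argon; then AcOH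
Reagents that add atoms: none
Why: Fluoride-induced global deprotection, by desilylation of the two aryl silyl ethers and by β-elimination (fluoride attack on silicon with loss of ethene) of the two 2-(trimethylsilyl)ethyl aryl ethers whose phenoxide leaving groups are stabilised by the ortho ketone, should free the four phenols without acid, so that the alkene and the allyl aryl ether survive.

**Compound list**

1 | 4-chloro-2,6-difluorobenzaldehyde | O=Cc1c(F)cc(Cl)cc1F | starting material
2 | 2-(trimethylsilyl)ethanol | C[Si](C)(C)CCO | starting material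
3 | 4-chloro-2,6-bis[2-(trimethylsilyl)ethoxy]benzaldehyde | O=Cc1c(OCC[Si](C)(C)C)cc(Cl)cc1OCC[Si](C)(C)C | intermediate
4 | lithium {4-chloro-2,6-bis[2-(trimethylsilyl)ethoxy]phenyl}{[2-(dimethylamino)ethyl](methyl)amino}methanolate (racemic) | [Li+].[O-]C(N(C)CCN(C)C)c1c(OCC[Si](C)(C)C)cc(Cl)cc1OCC[Si](C)(C)C | intermediate (not isolated)
5 | lithium {4-chloro-3-lithio-2,6-bis[2-(trimethylsilyl)ethoxy]phenyl}{[2-(dimethylamino)ethyl](methyl)amino}methanolate (racemic) | [Li+].[O-]C(N(C)CCN(C)C)c1c(OCC[Si](C)(C)C)cc(Cl)c([Li])c1OCC[Si](C)(C)C | intermediate (not isolated)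
6 | 4-chloro-3-(hydroxymethyl)-2,6-bis[2-(trimethylsilyl)ethoxy]benzaldehyde | O=Cc1c(OCC[Si](C)(C)C)cc(Cl)c(CO)c1OCC[Si](C)(C)C | intermediate
7 | {6-chloro-3-formyl-2,4-bis[2-(trimethylsilyl)ethoxy]phenyl}methyl methanesulfonate | O=Cc1c(OCC[Si](C)(C)C)cc(Cl)c(COS(C)(=O)=O)c1OCC[Si](C)(C)C | intermediate (not isolated)
8 | 4-chloro-3-(chloromethyl)-2,6-bis[2-(trimethylsilyl)ethoxy]benzaldehyde | O=Cc1c(OCC[Si](C)(C)C)cc(Cl)c(CCl)c1OCC[Si](C)(C)C | intermediate
9 | prop-2-yn-1-ol | C#CCO | starting material
10 | 4-methyl-2,5-dihydro-1,2-oxamagnesole (chelated Z-alkenylmagnesium alkoxide) | CC1=C[Mg]OC1 | intermediate (not isolated)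
11 | 4-methyl-1,2-oxaborol-2(5H)-ol | CC1=CB(O)OC1 | intermediate
12 | 4-chloro-3-[(2Z)-4-hydroxy-3-methylbut-2-en-1-yl]-2,6-bis[2-(trimethylsilyl)ethoxy]benzaldehyde | O=Cc1c(OCC[Si](C)(C)C)cc(Cl)c(C/C=C(C)\CO)c1OCC[Si](C)(C)C | intermediate (not isolated)
13 | 3-methyl-6,8-bis[2-(trimethylsilyl)ethoxy]-2,5-dihydro-1-benzoxepine-7-carbaldehyde | CC1=CCc2c(cc(OCC[Si](C)(C)C)c(C=O)c2OCC[Si](C)(C)C)OC1 | intermediate
14 | 4-(2-bromoethyl)-1,2-dimethoxybenzene | COc1ccc(CCBr)cc1OC | starting material
15 | 4-(2-bromoethyl)benzene-1,2-diol | Oc1ccc(CCBr)cc1O | intermediate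
16 | 4-(2-bromoethyl)-1,2-bis(tert-butyldimethylsilyloxy)benzene | CC(C)(C)[Si](C)(C)Oc1ccc(CCBr)cc1O[Si](C)(C)C(C)(C)C | intermediate
17 | {2-[3,4-bis(tert-butyldimethylsilyloxy)phenyl]ethyl}magnesium bromide | CC(C)(C)[Si](C)(C)Oc1ccc(CC[Mg]Br)cc1O[Si](C)(C)C(C)(C)C | intermediate (not isolated)
18 | 3-[3,4-bis(tert-butyldimethylsilyloxy)phenyl]-1-{3-methyl-6,8-bis[2-(trimethylsilyl)ethoxy]-2,5-dihydro-1-benzoxepin-7-yl}propan-1-ol (racemic) | CC1=CCc2c(cc(OCC[Si](C)(C)C)c(C(O)CCc3ccc(O[Si](C)(C)C(C)(C)C)c(O[Si](C)(C)C(C)(C)C)c3)c2OCC[Si](C)(C)C)OC1 | intermediate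
19 | 3-[3,4-bis(tert-butyldimethylsilyloxy)phenyl]-1-{3-methyl-6,8-bis[2-(trimethylsilyl)ethoxy]-2,5-dihydro-1-benzoxepin-7-yl}propan-1-one | CC1=CCc2c(cc(OCC[Si](C)(C)C)c(C(=O)CCc3ccc(O[Si](C)(C)C(C)(C)C)c(O[Si](C)(C)C(C)(C)C)c3)c2OCC[Si](C)(C)C)OC1 | intermediate
20 | 3-(3,4-dihydroxyphenyl)-1-(6,8-dihydroxy-3-methyl-2,5-dihydro-1-benzoxepin-7-yl)propan-1-one | CC1=CCc2c(cc(O)c(C(=O)CCc3ccc(O)c(O)c3)c2O)OC1 | target

**Step count.** Total: 10 steps. Longest linear sequence: 7 steps (steps 1, 2, 3, 5, 8, 9, 10).

**Steps most likely to fail, with fallbacks**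

Step 5. The one-pot annulation may fail through insertion of palladium into the aryl C–Cl bond before the benzylic coupling, through β-hydride elimination at the palladium alkoxide stage, or through palladium-induced ionisation of the allyl aryl ether once the ring has formed. The ring would then be closed by olefin metathesis instead. Setting out from 8, Suzuki–Miyaura coupling with vinylboronic acid pinacol ester (Pd(PPh3)4, K2CO3, dioxane/H2O, 70 °C) should give 3-allyl-4-chloro-2,6-bis[2-(trimethylsilyl)ethoxy]benzaldehyde F1. Palladium-catalysed etherification of its aryl chloride with 2-methylprop-2-en-1-ol (Pd(OAc)2, 2-(di-tert-butylphosphino)-1,1′-binaphthyl, Cs2CO3, toluene, 80 °C) should give 3-allyl-4-[(2-methylprop-2-en-1-yl)oxy]-2,6-bis[2-(trimethylsilyl)ethoxy]benzaldehyde F2. Ring-closing metathesis with the second-generation Grubbs catalyst (CH2Cl2, 40 °C) should then form the trisubstituted C3=C4 alkene and return to the route at 13.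

Step 2. The metalation may be incomplete, the ortho-chloro aryllithium may lose LiCl to an aryne on warming, or the capture of gaseous formaldehyde may be inefficient. Setting out from 3, electrophilic bromination (NBS, MeCN, rt) at the only free type of ring position should give 3-bromo-4-chloro-2,6-bis[2-(trimethylsilyl)ethoxy]benzaldehyde F3. Stille coupling with (tributylstannyl)methanol (Pd(PPh3)4, dioxane, 90 °C), which is selective for the C–Br over the C–Cl bond, should then return to the route at 6.

Step 4. Borylation of the chelated alkenylmagnesium alkoxide may be sluggish, and the small water-soluble oxaborole may be lost on isolation. Setting out from 9, the same carbomagnesiation quenched with I2 should give (Z)-3-iodo-2-methylprop-2-en-1-ol F4. Miyaura borylation (B2pin2, PdCl2(PPh3)2, KOPh, toluene, 50 °C) should give (Z)-2-methyl-3-(4,4,5,5-tetramethyl-1,3,2-dioxaborolan-2-yl)prop-2-en-1-ol F5, a lipophilic partner that can be purified by chromatography. It would take the place of 11 in step 5 and so return to the route at 13.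

**Further compounds**

F1 | step 5 | 3-allyl-4-chloro-2,6-bis[2-(trimethylsilyl)ethoxy]benzaldehyde | O=Cc1c(OCC[Si](C)(C)C)cc(Cl)c(CC=C)c1OCC[Si](C)(C)C
F2 | step 5 | 3-allyl-4-[(2-methylprop-2-en-1-yl)oxy]-2,6-bis[2-(trimethylsilyl)ethoxy]benzaldehyde | O=Cc1c(OCC[Si](C)(C)C)cc(OCC(C)=C)c(CC=C)c1OCC[Si](C)(C)C
F3 | step 2 | 3-bromo-4-chloro-2,6-bis[2-(trimethylsilyl)ethoxy]benzaldehyde | O=Cc1c(OCC[Si](C)(C)C)cc(Cl)c(Br)c1OCC[Si](C)(C)C
F4 | step 4 | (Z)-3-iodo-2-methylprop-2-en-1-ol | C/C(CO)=C/I
F5 | step 4 | (Z)-2-methyl-3-(4,4,5,5-tetramethyl-1,3,2-dioxaborolan-2-yl)prop-2-en-1-ol | C/C(CO)=C/B1OC(C)(C)C(C)(C)O1
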